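Ring B is treated as a folded polyketide. Its lactone carbonyl hangs on C1′, the phenol O on C2′ and the depside O on C4′ form a resorcylate pair, the diaryl-ether O sits on C5′, and the lactol carbon sits on C6′. The C1′–C6′ bond is therefore closed last, by intramolecular aldol addition within an open 3,5,7-triketo ester. That precursor carries the finished ring A as an aryloxy group on C6, a benzyloxymethyl group on C4 and a dimethyl acetal next to the C7 ketone. One operation delivers the hexasubstituted arene and the hindered diaryl ether, with no aryl–oxygen coupling. The chain is unmasked from a dioxinone; the labile lactol centre is fixed as a crystalline pseudo-ester.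

Key step: step 11

Assumption: the lactol carbon epimerises by ring–chain tautomerism in protic or basic media, so the S configuration is set on a configurationally stable pseudo-ester and released only in the last, neutral step; which enantiomer of 1-phenylethanol makes the S epimer the less soluble one must be found by trial.

Step 1
Reactants: 1 orsellinic acid (2,4-dihydroxy-6-methylbenzoic acid)
Product: 2 tert-butyl 2,4-dihydroxy-6-methylbenzoate
Conditions: Cl3CC(=NH)Ot-Bu (2.5 equiv), THF–cyclohexane, rt
Reagents that add atoms: tert-butyl 2,2,2-trichloroacetimidate, CC(C)(C)OC(=N)C(Cl)(Cl)Cl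
Why: The acid protonates the imidate and is tert-butylated through the resulting ion pair (trichloroacetimidate esterification) at room temperature, which avoids decarboxylation of this salicylic-type acid, leaves the phenols alone, and installs the bulky ester that later shields the ring A carboxyl carbon from the neighbouring enolate.

Step 2
Reactants: 2 tert-butyl 2,4-dihydroxy-6-methylbenzoate
Product: 3 tert-butyl 4-(benzyloxy)-2-hydroxy-6-methylbenzoate
Conditions: BnBr (1.05 equiv), K2CO3, acetone, 56 °C
Reagents that add atoms: benzyl bromide, BrCc1ccccc1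
Why: Williamson etherification takes the free 4-OH because the 2-OH is tied up in a hydrogen bond to the ester, and benzyl is chosen since it can leave in the final neutral hydrogenolysis, whereas a methyl ether would demand boron halides that ionise the lactol centre.

Step 3
Reactants: 3 tert-butyl 4-(benzyloxy)-2-hydroxy-6-methylbenzoate
Product: 4 tert-butyl 4-(benzyloxy)-3-formyl-2-hydroxy-6-methylbenzoate
Conditions: MgCl2, Et3N, (CH2O)n, MeCN, 80 °C; cold aq. citric acid work-up
Reagents that add atoms: paraformaldehyde (as formaldehyde), C=O
Why: In the Casnati–Skattebøl ortho-formylation the magnesium phenoxide delivers formaldehyde through a chelate to its only free ortho carbon, C3, and a second formaldehyde oxidises the benzylic alkoxide by hydride transfer, all under non-acidic conditions that the tert-butyl ester tolerates.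

Step 4
Reactants: 4 tert-butyl 4-(benzyloxy)-3-formyl-2-hydroxy-6-methylbenzoate
Product: 5 tert-butyl 4-(benzyloxy)-3-(dimethoxymethyl)-2-hydroxy-6-methylbenzoate
Conditions: HC(OMe)3, MeOH, PPTS (5 mol %), rt; Et3N quench, evaporate, use crude
Reagents that add atoms: trimethyl orthoformate, COC(OC)OC; methanol, CO
Why: Acid-catalysed acetalisation is driven by the orthoformate as water scavenger, and the mask is indispensable because a free ortho-formyl group would be attacked by the later aryloxy-ketone enolate (Rap–Stoermer benzofuran closure); the acetal beside the free phenol is labile and is therefore quenched basic and used crude.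

Step 5
Reactants: 5 tert-butyl 4-(benzyloxy)-3-(dimethoxymethyl)-2-hydroxy-6-methylbenzoate; 6 3-bromo-1,1-dimethoxypropan-2-one
Product: 7 tert-butyl 4-(benzyloxy)-3-(dimethoxymethyl)-2-(3,3-dimethoxy-2-oxopropoxy)-6-methylbenzoate (aryloxy ketone)
Conditions: Cs2CO3 (1.2 equiv), DMF, 0 °C → rt
Reagents that add atoms: none
Why: The caesium phenoxide displaces bromide from the activated α-bromo ketone (SN2, Williamson type), so the oxygen that will bridge the two arenes is attached to chain carbon C6 without any aryl–oxygen coupling.

Step 6
Reactants: 8 2,2,6-trimethyl-4H-1,3-dioxin-4-one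
Product: 9 tert-butyl 2-(2,2-dimethyl-4-oxo-4H-1,3-dioxin-6-yl)acetate
Conditions: LiHMDS (2.1 equiv), THF, −78 °C; Boc2O, −78 → −20 °C; aq. NH4Cl
Reagents that add atoms: di-tert-butyl dicarbonate, CC(C)(C)OC(=O)OC(=O)OC(C)(C)C
Why: The lithium dienolate of the dioxinone is acylated at its exocyclic γ-carbon by the dicarbonate (vinylogous Claisen-type C-carboxylation), the second equivalent of base absorbing the more acidic product.

Step 7
Reactants: 9 tert-butyl 2-(2,2-dimethyl-4-oxo-4H-1,3-dioxin-6-yl)acetate; 10 benzyl chloromethyl ether
Product: 11 tert-butyl 3-(benzyloxy)-2-(2,2-dimethyl-4-oxo-4H-1,3-dioxin-6-yl)propanoate (racemic)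
Conditions: NaH (1.0 equiv), THF, 0 °C; 10, Bu4NI (10 mol %), 0 °C → rt
Reagents that add atoms: none
Why: The anion of 9 is a vinylogous malonate whose oxygen termini are ester oxygens, so the hard chloromethyl ether ends on carbon as in a malonate alkylation instead of on oxygen as it tends to with β-diketone enolates; the new stereocentre is racemic and becomes sp2 in step 11.

Step 8
Reactants: 11 tert-butyl 3-(benzyloxy)-2-(2,2-dimethyl-4-oxo-4H-1,3-dioxin-6-yl)propanoate
Product: 12 3-(benzyloxy)-2-(2,2-dimethyl-4-oxo-4H-1,3-dioxin-6-yl)propanoic acid (racemic)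
Conditions: TFA–CH2Cl2 (1:3), 0 °C → rt; toluene azeotrope, use at once
Reagents that add atoms: none
Why: Acidolysis (AAL1) removes the tert-butyl group as isobutene while the dioxinone and the primary benzyl ether are stable to trifluoroacetic acid, and the vinylogous malonic half-acid is kept cold and used at once to avoid decarboxylation.

Step 9
Reactants: 7 aryloxy ketone; 12 dioxinone acid
Product: 14 diketo-dioxinone (chain C1–C3 masked as dioxinone; tautomer and diastereomer mixture), via acid chloride 13 (not isolated)
Conditions: 12, (COCl)2, DMF (cat.), CH2Cl2, 0 °C, evaporate; add slowly to 7, MgBr2·OEt2 (3 equiv), i-Pr2NEt (4 equiv), CH2Cl2, 0 °C; pH 5 buffer work-up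
Reagents that add atoms: oxalyl chloride, O=C(Cl)C(=O)Cl (supplies the chlorine of 13 only)
Why: Magnesium chelation acidifies the ArOCH2 protons so that the amine forms the enolate reversibly and the acid chloride acylates it on carbon (soft-enolisation synthesis of 1,3-diketones from ketones); reversible proton transfer tolerates the acidic α-hydrogen of 13, the product leaves the equilibrium as its magnesium diketonate, the dioxinone leaves only one acyl carbon open to attack so the benzyloxymethyl group must end on C4, and the tert-butyl ester blocks Dieckmann closure onto ring A.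

Step 10
Reactants: 14 diketo-dioxinone; 15 allyl alcohol
Product: 17 allyl 6-aryloxy-4-(benzyloxymethyl)-8,8-dimethoxy-3,5,7-trioxooctanoate (aryl = ring A unit of 7; tautomer mixture), via acylketene 16 (not isolated)
Conditions: 15 (10 equiv), PhMe, 110 °C, 45 min; evaporate, use crude
Reagents that add atoms: none
Why: Retro-hetero-Diels–Alder loss of acetone gives the acylketene, which the excess primary alcohol traps faster than the C5 enol can (ketene-trapping route to β-keto esters), and the allyl ester is chosen because it can later be removed by neutral Pd(0) chemistry that leaves the depsidone lactone intact.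

Step 11
Reactants: 17 aryloxy 3,5,7-triketo ester
Product: 19 allyl 3-[(benzyloxy)methyl]-5-[3-(benzyloxy)-6-(tert-butoxycarbonyl)-2-(dimethoxymethyl)-5-methylphenoxy]-6-(dimethoxymethyl)-2,4-dihydroxybenzoate, via cyclic aldol 18 (not isolated)
Conditions: Et3N (3 equiv), AcOH (1 equiv), CH2Cl2, 0 °C → rt
Reagents that add atoms: none
Why: The buffer enolises the C2 methylene between the allyl ester and the C3 ketone, this carbon adds to the C7 ketone, which the electron-withdrawing acetal neighbour makes the most electrophilic carbonyl of the chain, and E1cB loss of water from aldol 18 followed by enolisation of the C3 and C5 ketones gives arene 19 irreversibly. The closest known reaction type is the biomimetic aldol aromatisation of 3,5,7-triketo esters to resorcylates under weak base. The single ring closes in a 6-(enolexo)-exo-trig mode and forms the C2–C7 bond, which is C1′–C6′ of ring B. No stereocentre is created, because C4 and C6 of the chain both become sp2. The step needs aldol closure to beat Claisen, pyrone and Dieckmann pathways: Claisen attack of C6 on the ester would give a quaternary carbon that cannot aromatise and so stays reversible, pyrone formation needs acid or heat, and the tert-butyl ester shields the ring A carboxyl from the C6 enolate. Weak base and low temperature also hold back E1cB loss of benzyl alcohol from C4.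

Step 12
Reactants: 19 diaryl ether
Product: 20 4-(benzyloxy)-2-{3-(allyloxycarbonyl)-5-[(benzyloxy)methyl]-2-formyl-4,6-dihydroxyphenoxy}-3-formyl-6-methylbenzoic acid
Conditions: TFA–CH2Cl2 (1:4), H2O (10 equiv), 0 °C → rt
Reagents that add atoms: water, O
Why: Trifluoroacetic acid cleaves the ring A tert-butyl ester by AAL1 ionisation and, with water, hydrolyses both acetals, while the allyl ester and the benzyl ethers persist, the benzylic ether of ring B being protected from ionisation by the para-formyl group that appears at once.

Step 13
Reactants: 20 seco acid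
Product: 21 depsidone allyl ester (seven-membered lactone between the ring A carboxyl and O-C4′; both formyl groups free)
Conditions: DCC (1.3 equiv), CH2Cl2–PhMe, 2 mM, rt
Reagents that add atoms: none
Why: Carbodiimide activation of the only carboxylic acid and attack by the C4′ phenol, the sole hydroxyl within reach (the C2′ phenol is para to the ether), closes the depsidone ring, a standard lactonisation of 2-(2-hydroxyaryloxy)benzoic acids that tolerates formyl groups.

Step 14
Reactants: 21 depsidone allyl ester
Product: 22 di-O-benzyl salazinic acid (hydroxyphthalide lactol, racemic and interconverting)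
Conditions: Pd(PPh3)4 (5 mol %), p-TolSO2H (1.2 equiv), CH2Cl2, rt
Reagents that add atoms: none
Why: Tsuji–Trost-type deallylation transfers the allyl group to the sulfinate under weakly acidic conditions, and the freed 2-formylbenzoic acid closes spontaneously to the hydroxyphthalide because buttressing in the hexasubstituted ring favours the cyclic tautomer; the lactol carbon forms racemic and keeps interconverting.

Step 15
Reactants: 22 lactol; 23 1-phenylethanol, in the enantiomer that leads to the S acetal
Product: 24 (S)-3-(1-phenylethoxy)phthalide pseudo-ester of di-O-benzyl salazinic acid (S at the acetal carbon)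
Conditions: 23 (1.5 equiv), CSA (10 mol %), 4 Å MS, PhMe, 40 °C; then heptane, seed, slurry at 20 °C with the acid still present; filter
Reagents that add atoms: none
Why: Acid-catalysed pseudo-ester formation (lactol to 3-alkoxyphthalide) is reversible, so both epimers at the acetal carbon interconvert through the oxocarbenium ion or the open hemiacetal while the less soluble (S)-acetal diastereomer crystallises, a crystallisation-induced diastereomer transformation of the kind used for butenolide and phthalide pseudo-esters of chiral alcohols, which sets the S centre under solubility control by the auxiliary.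

Step 16
Reactants: 24 pseudo-ester
Product: 25 (S)-salazinic acid (target)
Conditions: H2 (1 atm), 10% Pd/C, EtOAc, 0–5 °C; filter and concentrate cold, crystallise
Reagents that add atoms: none
Why: Hydrogenolysis breaks only the three O–C bonds on the side of the unhindered phenyl rings (benzyl ether cleavage, as in the release of lactols from benzyl glycosides), so no bond to the acetal carbon is touched and the S configuration is retained, while the crowded, hydrogen-bonded aldehyde and the hindered ArCH2OH react much more slowly and the cold neutral aprotic medium slows ring–chain tautomerism.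

Compound list
1 | orsellinic acid | Cc1cc(O)cc(O)c1C(=O)O | starting material
2 | tert-butyl 2,4-dihydroxy-6-methylbenzoate | Cc1cc(O)cc(O)c1C(=O)OC(C)(C)C | intermediate
3 | tert-butyl 4-(benzyloxy)-2-hydroxy-6-methylbenzoate | Cc1cc(OCc2ccccc2)cc(O)c1C(=O)OC(C)(C)C | intermediate
4 | tert-butyl 4-(benzyloxy)-3-formyl-2-hydroxy-6-methylbenzoate | Cc1cc(OCc2ccccc2)c(C=O)c(O)c1C(=O)OC(C)(C)C | intermediate
5 | tert-butyl 4-(benzyloxy)-3-(dimethoxymethyl)-2-hydroxy-6-methylbenzoate | Cc1cc(OCc2ccccc2)c(C(OC)OC)c(O)c1C(=O)OC(C)(C)C | intermediate
6 | 3-bromo-1,1-dimethoxypropan-2-one | COC(OC)C(=O)CBr | starting material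
7 | aryloxy ketone, tert-butyl 4-(benzyloxy)-3-(dimethoxymethyl)-2-(3,3-dimethoxy-2-oxopropoxy)-6-methylbenzoate | COC(OC)C(=O)COc1c(C(OC)OC)c(OCc2ccccc2)cc(C)c1C(=O)OC(C)(C)C | intermediate
8 | 2,2,6-trimethyl-4H-1,3-dioxin-4-one | CC1=CC(=O)OC(C)(C)O1 | starting material
9 | tert-butyl 2-(2,2-dimethyl-4-oxo-4H-1,3-dioxin-6-yl)acetate | CC1(C)OC(=O)C=C(CC(=O)OC(C)(C)C)O1 | intermediate
10 | benzyl chloromethyl ether | ClCOCc1ccccc1 | starting material
11 | tert-butyl 3-(benzyloxy)-2-(2,2-dimethyl-4-oxo-4H-1,3-dioxin-6-yl)propanoate, racemic | CC1(C)OC(=O)C=C(O1)C(COCc2ccccc2)C(=O)OC(C)(C)C | intermediate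
12 | 3-(benzyloxy)-2-(2,2-dimethyl-4-oxo-4H-1,3-dioxin-6-yl)propanoic acid, racemic | CC1(C)OC(=O)C=C(O1)C(COCc2ccccc2)C(=O)O | intermediate
13 | acid chloride of 12 (not isolated) | CC1(C)OC(=O)C=C(O1)C(COCc2ccccc2)C(=O)Cl | intermediate
14 | diketo-dioxinone, tert-butyl 4-(benzyloxy)-2-{[6-(benzyloxy)-5-(2,2-dimethyl-4-oxo-4H-1,3-dioxin-6-yl)-1,1-dimethoxy-2,4-dioxohexan-3-yl]oxy}-3-(dimethoxymethyl)-6-methylbenzoate, stereoisomer and tautomer mixture | CC1(C)OC(=O)C=C(O1)C(COCc2ccccc2)C(=O)C(Oc2c(C(OC)OC)c(OCc3ccccc3)cc(C)c2C(=O)OC(C)(C)C)C(=O)C(OC)OC | intermediate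
15 | allyl alcohol | C=CCO | starting material
16 | acylketene from 14 (not isolated) | O=C=CC(=O)C(COCc1ccccc1)C(=O)C(Oc1c(C(OC)OC)c(OCc2ccccc2)cc(C)c1C(=O)OC(C)(C)C)C(=O)C(OC)OC | intermediate
17 | aryloxy 3,5,7-triketo ester (allyl ester), tautomer mixture | C=CCOC(=O)CC(=O)C(COCc1ccccc1)C(=O)C(Oc1c(C(OC)OC)c(OCc2ccccc2)cc(C)c1C(=O)OC(C)(C)C)C(=O)C(OC)OC | intermediate
18 | cyclic aldol, 2-hydroxy-4,6-dioxocyclohexanecarboxylate (not isolated) | C=CCOC(=O)C1C(=O)C(COCc2ccccc2)C(=O)C(Oc2c(C(OC)OC)c(OCc3ccccc3)cc(C)c2C(=O)OC(C)(C)C)C1(O)C(OC)OC | intermediate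
19 | diaryl ether with complete hexasubstituted ring B | C=CCOC(=O)c1c(O)c(COCc2ccccc2)c(O)c(Oc2c(C(OC)OC)c(OCc3ccccc3)cc(C)c2C(=O)OC(C)(C)C)c1C(OC)OC | intermediate
20 | seco acid dialdehyde | C=CCOC(=O)c1c(O)c(COCc2ccccc2)c(O)c(Oc2c(C=O)c(OCc3ccccc3)cc(C)c2C(=O)O)c1C=O | intermediate
21 | depsidone allyl ester | Cc1cc(OCc4ccccc4)c(C=O)c2c1C(=O)Oc1c(COCc4ccccc4)c(O)c(C(=O)OCC=C)c(C=O)c1O2 | intermediate
22 | di-O-benzyl salazinic acid, lactol racemic | Cc1cc(OCc4ccccc4)c(C=O)c2c1C(=O)Oc1c(COCc4ccccc4)c(O)c3c(c1O2)C(O)OC3=O | intermediate
23 | 1-phenylethanol (one enantiomer; its stereocentre is left unspecified in the SMILES of 23 and 24) | CC(O)c1ccccc1 | starting material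
24 | (S)-acetal, 1-phenylethyl pseudo-ester of di-O-benzyl salazinic acid | Cc1cc(OCc4ccccc4)c(C=O)c2c1C(=O)Oc1c(COCc4ccccc4)c(O)c3c(c1O2)[C@@H](OC(C)c4ccccc4)OC3=O | intermediate
25 | (S)-salazinic acid, CNP0166154.1 | Cc1cc(O)c(C=O)c2c1C(=O)Oc1c(CO)c(O)c3c(c1O2)[C@@H](O)OC3=O | target

Total step count: 16. Longest linear sequence: 13 (steps 1–5 and 9–16). The side branch is steps 6–8.

Steps most likely to fail

Step 11. An enol oxygen may lactonise onto the allyl ester, benzyl alcohol may be lost from C4 by β-elimination, or the reaction may stall at the aldol stage. The fallback aromatises before the chain is opened and sets out from 14. Treatment with Et3N in CH2Cl2 lets the ring carbon C5 of the intact dioxinone (chain C2) add to the same ketone. In this form there is neither a ketene nor an open ester, so no pyrone can form, and the product is the acetonide-bridged resorcylate (benzodioxinone) F4. Sodium allyloxide in allyl alcohol–THF then opens the dioxinone ring with loss of acetone, and the route is rejoined at 19.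

Step 9. Proton transfer from the acidic acyl donor may lead to ketene formation and self-condensation, acylation may occur on oxygen, or the magnesium salt may activate the aryl acetal so that the enolate closes onto it. The fallback inverts the roles of the fragments, so that every acyl donor is non-acidic and no Lewis acid is present. It sets out from 5:
- Alkylation with 2-chloro-N-methoxy-N-methylacetamide (K2CO3, NaI, DMF) gives the aryloxy Weinreb amide F1.
- Addition of the lithium dienolate of 8 (THF, −78 °C) gives the keto-dioxinone F2.
- The dianion of F2 (LDA, 2.2 equiv) is acylated at the aryloxy-bearing carbon with methyl dimethoxyacetate to give the unsubstituted diketo-dioxinone F3.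
- The dianion of F3 is alkylated by 10 at its less stabilised carbon C4, which rejoins the route at 14.

Step 15. The two epimers may show no useful solubility difference, epimerisation may be too slow to feed the crystals, or the acid may dehydrate the auxiliary. The fallback gives up the auxiliary and sets out from 22. Benzyl alcohol with CSA and molecular sieves gives the racemic benzyl pseudo-ester F5. F5 is resolved on a chiral stationary phase, with the unwanted enantiomer racemised by CSA and recycled. This gives the (S)-benzyl pseudo-ester F6. Hydrogenolysis under the conditions of step 16 rejoins the route at 25.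

Further compounds
F1 | step 9 | tert-butyl 4-(benzyloxy)-3-(dimethoxymethyl)-2-{2-[methoxy(methyl)amino]-2-oxoethoxy}-6-methylbenzoate | CON(C)C(=O)COc1c(C(OC)OC)c(OCc2ccccc2)cc(C)c1C(=O)OC(C)(C)C
F2 | step 9 | keto-dioxinone, tert-butyl 4-(benzyloxy)-3-(dimethoxymethyl)-2-[3-(2,2-dimethyl-4-oxo-4H-1,3-dioxin-6-yl)-2-oxopropoxy]-6-methylbenzoate | CC1(C)OC(=O)C=C(CC(=O)COc2c(C(OC)OC)c(OCc3ccccc3)cc(C)c2C(=O)OC(C)(C)C)O1
F3 | step 9 | diketo-dioxinone without the benzyloxymethyl group | CC1(C)OC(=O)C=C(CC(=O)C(Oc2c(C(OC)OC)c(OCc3ccccc3)cc(C)c2C(=O)OC(C)(C)C)C(=O)C(OC)OC)O1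
F4 | step 11 | acetonide-bridged resorcylate (2,2-dimethyl-4H-1,3-benzodioxin-4-one form of ring B) | CC1(C)Oc2c(COCc3ccccc3)c(O)c(Oc3c(C(OC)OC)c(OCc4ccccc4)cc(C)c3C(=O)OC(C)(C)C)c(C(OC)OC)c2C(=O)O1
F5 | step 15 | racemic benzyl pseudo-ester of di-O-benzyl salazinic acid | Cc1cc(OCc4ccccc4)c(C=O)c2c1C(=O)Oc1c(COCc4ccccc4)c(O)c3c(c1O2)C(OCc4ccccc4)OC3=O
F6 | step 15 | (S)-benzyl pseudo-ester of di-O-benzyl salazinic acid | Cc1cc(OCc4ccccc4)c(C=O)c2c1C(=O)Oc1c(COCc4ccccc4)c(O)c3c(c1O2)[C@@H](OCc4ccccc4)OC3=O
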